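Compound numbers 1–20 are those of the steps and the compound list. Fl stands for the (2S,4R)-7-(benzyloxy)-2-[3,4-bis(benzyloxy)phenyl]chroman-4-yl group, in which the 2-aryl group and the bond from C4 are trans.

## The problem

Compound 20 is a 3-deoxy proanthocyanidin dimer. An upper (2S,4R)-7,3′,4′-trihydroxyflavan (benzo ring A, pyran ring C, catechol ring B; 2-aryl and 4-aryl trans) is bonded through C4 of ring C to C8 of a lower (2R,3R)-epigallocatechin unit (benzo ring D, pyran ring F, pyrogallol ring E; 2-aryl and 3-hydroxyl cis). The C4–C8 bond joins a benzylic stereocentre to a fully substituted phloroglucinol-type ring and must reach C8, not the equally electron-rich C6. The four stereocentres form two remote pairs. Upper C2 can direct C4, because a nucleophile adding to the C4 cation meets the 2-aryl group across the half-chair. Lower C2 can direct C3, because a hydride adds to a 3-ketone anti to the 2-aryl group. Neither pair can be trusted to direct the other across the interflavan bond, so upper C2 and lower C2 each need an external chiral reagent. The free compound has eight phenols, among them an air-sensitive catechol and pyrogallol; the C4–C8 bond cleaves by retro-Friedel–Crafts reaction in strong acid, the 2-aryl benzylic ether bonds of both pyran rings open under acid, and a 2-arylchroman-3-one epimerises easily at C2. All phenols therefore stay as benzyl ethers until the last step, and everything after the C4–C8 bond must be mild. The feature the plan uses is that in ring F both C2 (bonded to O1 and ring E) and C3 (bearing the hydroxyl) carry oxygen. The C2–C3 bond can thus be traced to two carbonyl carbons: a gallate ester on the ring D oxygen that becomes O1, and an acetaldehyde chain on C4a whose methylene becomes C4. Reductive coupling of the two gives a C2=C3 enol ether from which both lower stereocentres are set afterwards.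

## Retrosynthesis

**20 from 19.** Eight O–benzyl bonds are cut. Benzyl ethers tolerate every reagent of the route and fall in one neutral hydrogenolysis, which the sensitive polyphenol needs. The secondary alcohol of 19 is left free, so no ninth group is required.

**19 from 18, 17 and 15.** The C3–H bond of 19 is cut back to ketone 18, the ketone to the 2,3-trans alcohol 17, and the C2–H and C3–O bonds of 17 to enol ether 15. Hydroboration adds H and B syn, so it can only give the trans alcohol. The cis isomer is reached by oxidation and reduction with a bulky hydride, a pairing that is dependable for benzylated flavan-3-ols. A direct cis route through an epoxide of 15 would pass through a benzylic oxocarbenium ion and was set aside. The forward steps must control the face of addition at lower C2 by the reagent and must not epimerise C2 in 18.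

**15 from 14 (key cut).** The C2=C3 bond is cut to the ester carbonyl and the aldehyde carbonyl of 14. Cutting O1–C2 or rebuilding ring D would leave a stereocentre or a polysubstituted arene to be made during ring closure. This cut removes ring F and both lower stereocentres at once and turns ring E into a gallic acid derivative. The forward reaction must favour intramolecular cross-coupling over intermolecular pinacol coupling, and the enol ether must survive isolation.

**14 from 12, and 12 from 9 and 10.** The aldehyde is traced to the allyl group of 12, and the ester C–O bond is cut to phenol 9 and acid 10 (activated as chloride 11). A terminal alkene is inert during acylation and lets the unstable arylacetaldehyde appear only one step before it is used. The acylation has to reach a phenol flanked by two ortho substituents.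

**9 from 8, and 8 from 7.** The C4a–CH2 bond is cut by a retro-Claisen step to allyl ether 8 and then to phenol 7. The rearrangement moves the allyl group from the one free oxygen to its neighbouring carbon, and the same oxygen is acylated later. O1 and C4 of ring F are therefore adjacent by construction, and because the other ortho carbon already carries Fl the linkage is necessarily 4→8.

**7 from 5 and 6.** The C4–C8 bond is cut to the flavan-4-yl cation derived from alcohol 5 and to commercial phenol 6. The neighbouring option, adding a ring D aryl-metal to ketone 4 and then removing the tertiary hydroxyl with a hydride, would deliver hydride along the axial path and leave the two aryl groups cis. Only cation capture delivers the aryl group itself along that path. The forward step needs attack ortho to the hydroxyl of 6 and approach trans to the 2-aryl group.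

**5 from 4, 4 from 2 and 3, 2 from 1.** The C2–aryl bond is cut to chromone 2 and boronic acid 3, and 2 comes from commercial 1 by benzylation. A chalcone cyclisation would give racemic 4; the catalytic conjugate addition sets upper C2 directly. Reduction of 4 to 5 only prepares the leaving group.

## Roads not taken

**Alternative 1:** The cut runs through ring D: lower C8–C8a, C6–C7 and C4a–C8a would form when siloxyalkyne A2 (the upper flavan with a triisopropylsilyloxyethynyl group on C4) is heated with cyclobutenone A3 (3-benzyloxy, with the propargyl chain that ends in ring E on C4). Opening of A3 to a vinylketene, [2+2] addition to the ynol ether, a second ring opening and 6π closure would give phenol A1. In A1 the only free hydroxyl is on C8a, the C7 oxygen is a silyl ether and C4a already carries the three carbons of ring F.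
- Merit: the substitution pattern of ring D is fixed by the two partners. The ortho/para question of step 4 and the thermal Claisen step do not arise, and in this respect the benzannulation is the better plan.
- Weak points: A2 needs a C(sp3)–C(sp) bond at C4 trans to the 2-aryl group and then a silyl ynol ether, a sensitive function usually reached in several steps. A3 needs a 4-alkylated 3-alkoxycyclobutenone, again several steps. After A1, ring F is still open, so a 6-endo addition of the phenol to the alkyne, a desilylation and the same stereochemical end game would follow.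
- Comparison: the step count would clearly exceed thirteen, and two fragile partners replace four commercial ones. Against the regiochemical certainty of A1 the chosen plan sets the steric bias for the less hindered ortho carbon of 6 and a fallback for step 4.

**Alternative 2:** Three bonds of upper ring C are cut: C4–C4a, O1–C2 and C2–aryl. Enal A5 (protected epigallocatechin with a propenal chain on C8), phenol A6 and arene A7 would be combined. Under a 2-[diaryl(trimethylsilyloxy)methyl]pyrrolidine, A6 would add through the carbon ortho to its hydroxyl to the β-carbon of the iminium ion of A5, and the phenol oxygen would close a hemiacetal. BF3·OEt2 would then ionise the hemiacetal and A7 would arylate C2 to give nonabenzyl ether A4, one hydrogenolysis from 20.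
- Merits: the plan is highly convergent and the end game is one step. Upper C4 is set by a catalyst and not by the substrate, which the chosen route cannot claim.
- Weak points: A5 presupposes the whole lower unit with both stereocentres and a regioselective three-carbon extension at C8, so most of a flavan-3-ol synthesis must come first. The β-carbon of A5 sits on an aryl ring with two ortho substituents, a poor acceptor for iminium catalysis. A6 is a singly activated phenol with two different ortho carbons, whereas this reaction type works best with naphthols and polyoxygenated phenols. The C2 arylation must give the 2,4-trans isomer and runs with BF3·OEt2 next to the acid-labile C4–C8 bond.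
- Comparison: shorter on paper after the fragments, but the cost of A5 and two untested selectivities outweigh this. The chosen plan builds the lower unit from a gallic acid derivative on the assembled skeleton.

**Alternative 3:** O1–C2 of ring F is cut. The ring D phenol of cis-epoxide A9 would open the epoxide at its benzylic carbon with inversion (6-endo), releasing the 3-hydroxyl cis to ring E and giving A8, which is the same compound as 19.
- Merits: both lower stereocentres come from one asymmetric epoxidation, the cis relationship appears directly, and steps 10 to 12 of the chosen plan collapse into one mild ring closure. This is the shortest end game of the four plans.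
- Weak points: A9 needs a Z-selective olefination and then an enantioselective cis-epoxidation on a chiral molecule full of oxidisable arenes. The benzylic epoxide carbon carries ring E, whose para benzyloxy group stabilises a cation, so the opening may lose its inversion and give the 2,3-trans isomer at the very centre the step is meant to control. A 5-exo attack at C3 would give a dihydrobenzofuran.
- Comparison: if the inversion held, A8 would be reached about two steps sooner. The chosen plan gives up that saving for a ring closure with no stereochemical content, followed by a reagent-controlled hydroboration and a well-established trans-to-cis correction.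

Key step: step 9

Assumption: the hand named for the oxazoline ligand (step 2) and for the pinene-derived borane (step 10) is the one predicted by the empirical models for cyclic enones and 1-arylcycloalkenes; the antipodal reagents are equally available if the sense proves opposite.

## Route

Step 1
Reactants: 1 7-hydroxy-4H-chromen-4-one
Product: 2 7-(benzyloxy)-4H-chromen-4-one
Conditions: BnBr, K2CO3, acetone, reflux
Reagents that add atoms: benzyl bromide, BrCc1ccccc1
Why: Williamson etherification of the acidic 7-hydroxyl; the benzyl ether fits the single final deprotection and the carbonate is too weak to open the pyranone ring.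

Step 2
Reactants: 2 7-(benzyloxy)-4H-chromen-4-one; 3 [3,4-bis(benzyloxy)phenyl]boronic acid
Product: 4 (2S)-7-(benzyloxy)-2-[3,4-bis(benzyloxy)phenyl]chroman-4-one
Conditions: Pd(OCOCF3)2 (5 mol %), (R)-t-BuPyOX (6 mol %), NH4PF6 (30 mol %), H2O (5 equiv), ClCH2CH2Cl, 60 °C
Reagents that add atoms: none
Why: Enantioselective conjugate addition of an arylboronic acid to a chromone under cationic divalent palladium with a pyridine–oxazoline ligand, a known route to flavanones. The aryl group inserts at C2 from the face set by the ligand (2S expected), and protonolysis of the palladium enolate releases the ketone.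

Step 3
Reactants: 4 (2S)-7-(benzyloxy)-2-[3,4-bis(benzyloxy)phenyl]chroman-4-one
Product: 5 (2S,4S)-7-(benzyloxy)-2-[3,4-bis(benzyloxy)phenyl]chroman-4-ol (2,4-cis)
Conditions: NaBH4, THF–MeOH, 0 °C
Reagents that add atoms: none
Why: Borohydride reduction; axial hydride attack on the flavanone with the 2-aryl group equatorial should give mainly the 2,4-cis alcohol. This carbinol centre is erased in step 4, so its purity does not matter.

Step 4
Reactants: 5 (2S,4S)-7-(benzyloxy)-2-[3,4-bis(benzyloxy)phenyl]chroman-4-ol; 6 3,5-bis(benzyloxy)phenol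
Product: 7 3,5-bis(benzyloxy)-2-Fl-phenol
Conditions: 6 (3 equiv), BF3·OEt2 (0.3 equiv), 4 Å molecular sieves, CH2Cl2, −40 → 0 °C
Reagents that add atoms: none
Why: Friedel–Crafts alkylation through the flavan-4-yl cation, which is stabilised by O1 and the para 7-benzyloxy group. Phenol 6 should react at a carbon ortho to its hydroxyl (two equivalent sites flanked by OH and OBn) rather than at the single carbon between two benzyloxy groups, as C8 is preferred over C6 in benzylated flavan-3-ols. Axial approach on the half-chair with the 2-aryl group equatorial should place the new aryl group trans to it (4R).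

Step 5
Reactants: 7 3,5-bis(benzyloxy)-2-Fl-phenol
Product: 8 allyl 3,5-bis(benzyloxy)-2-Fl-phenyl ether
Conditions: allyl bromide, K2CO3, DMF, rt → 50 °C
Reagents that add atoms: allyl bromide, C=CCBr
Why: Williamson etherification of the only free phenol; a polar aprotic solvent favours O- over C-allylation.

Step 6
Reactants: 8 allyl 3,5-bis(benzyloxy)-2-Fl-phenyl ether
Product: 9 2-allyl-3,5-bis(benzyloxy)-6-Fl-phenol
Conditions: PhNEt2 (degassed), 190 °C
Reagents that add atoms: none
Why: Aromatic Claisen rearrangement; the [3,3] shift to the one ortho carbon that bears hydrogen is followed by irreversible tautomerisation, which fixes the side chain on the future C4a next to the future O1.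

Step 7
Reactants: 9 2-allyl-3,5-bis(benzyloxy)-6-Fl-phenol; 10 3,4,5-tris(benzyloxy)benzoic acid
Product: 12 2-allyl-3,5-bis(benzyloxy)-6-Fl-phenyl 3,4,5-tris(benzyloxy)benzoate, via acid chloride 11 (not isolated)
Conditions: 10, (COCl)2, DMF (cat.), CH2Cl2, rt, evaporate; then 9, NaH, THF, 0 °C → rt
Reagents that add atoms: none
Why: Acid chloride formation and O-acylation of a sodium phenoxide; the phenol is flanked on both sides, so the phenoxide and acid chloride pair is used in place of a carbodiimide coupling.

Step 8
Reactants: 12 2-allyl-3,5-bis(benzyloxy)-6-Fl-phenyl 3,4,5-tris(benzyloxy)benzoate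
Product: 14 3,5-bis(benzyloxy)-2-Fl-6-(2-oxoethyl)phenyl 3,4,5-tris(benzyloxy)benzoate, via diol 13 (not isolated)
Conditions: OsO4 (2 mol %), NaIO4 (4 equiv), 2,6-lutidine, dioxane–H2O 3:1, rt; used crude
Reagents that add atoms: osmium tetroxide, O=[Os](=O)(=O)=O (transfers the oxygen); sodium periodate, [Na+].[O-]I(=O)(=O)=O (terminal oxidant)
Why: Lemieux–Johnson cleavage: osmium-catalysed dihydroxylation of the terminal alkene, then periodate glycol cleavage. It is gentler than ozone on the electron-rich benzyloxy arenes, and the lutidine buffer suppresses over-oxidation.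

Step 9
Reactants: 14 3,5-bis(benzyloxy)-2-Fl-6-(2-oxoethyl)phenyl 3,4,5-tris(benzyloxy)benzoate
Product: 15 5,7-bis(benzyloxy)-8-Fl-2-[3,4,5-tris(benzyloxy)phenyl]-4H-chromene
Conditions: TiCl3 (10 equiv), Zn dust (20 equiv), DME, reflux; 14 added by syringe pump over about 10 h to a final concentration of at most 0.005 M; aq. K2CO3 work-up, basic alumina
Reagents that add atoms: none
Why: Low-valent titanium made from TiCl3 and Zn transfers an electron to the more easily reduced aldehyde, and the titanium-bound ketyl carbon (future C3) adds to the ester carbonyl carbon (future C2). The resulting titanium 1,2-diolate is deoxygenated on the oxophilic metal to give the C2=C3 enol ether. The closest known reaction type is the titanium-mediated McMurry-type coupling of oxo-esters and oxo-amides to cyclic enol ethers, benzofurans and indoles. Ring F closes in the 6-exo-trig mode: the ring contains O1, C2, C3, C4, C4a and C8a, and the attacked C=O lies outside it. No stereocentre is formed, and upper C2 and C4 are remote from both carbonyl groups and cannot epimerise. The step needs intramolecular cross-coupling to win over intermolecular pinacol coupling and over plain reduction of the aldehyde. Slow addition at high dilution secures this, together with the substrate: the ester and the acetaldehyde chain are held ortho to each other on ring D, and the bulky Fl group on the other side pushes the ester towards the chain. The base work-up keeps the acid-sensitive enol ether from hydration or double-bond migration.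

Step 10
Reactants: 15 5,7-bis(benzyloxy)-8-Fl-2-[3,4,5-tris(benzyloxy)phenyl]-4H-chromene
Product: 17 (2R,3S)-5,7-bis(benzyloxy)-8-Fl-2-[3,4,5-tris(benzyloxy)phenyl]chroman-3-ol (2,3-trans), via alkylborane 16 (not isolated)
Conditions: IpcBH2 from (+)-α-pinene (freshly prepared), THF, −25 → 0 °C; then NaOH, H2O2, 0 °C → rt
Reagents that add atoms: hydrogen peroxide, OO
Why: Asymmetric hydroboration–oxidation; boron adds to C3 (β to the ring oxygen and away from the aryl group) syn to the hydrogen delivered to C2, so aryl and hydroxyl end up trans after oxidation with retention. The face is chosen by the chiral borane, which by the empirical model for 1-arylcycloalkenes should give 2R,3S.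

Step 11
Reactants: 17 (2R,3S)-5,7-bis(benzyloxy)-8-Fl-2-[3,4,5-tris(benzyloxy)phenyl]chroman-3-ol
Product: 18 (2R)-5,7-bis(benzyloxy)-8-Fl-2-[3,4,5-tris(benzyloxy)phenyl]chroman-3-one
Conditions: Dess–Martin periodinane, wet CH2Cl2, rt; used at once
Reagents that add atoms: none
Why: Dess–Martin oxidation is fast and close to neutral, which is how benzylated catechins are converted into flavan-3-ones without enolisation at the benzylic C2.

Step 12
Reactants: 18 (2R)-5,7-bis(benzyloxy)-8-Fl-2-[3,4,5-tris(benzyloxy)phenyl]chroman-3-one
Product: 19 (2R,3R)-5,7-bis(benzyloxy)-8-Fl-2-[3,4,5-tris(benzyloxy)phenyl]chroman-3-ol (2,3-cis)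
Conditions: LiBH(s-Bu)3, LiBr, THF, −78 °C; H2O quench
Reagents that add atoms: none
Why: Substrate-controlled reduction with a bulky hydride; attack anti to the 2-aryl group gives the alcohol cis to it (3R), and the low temperature with LiBr should prevent epimerisation at C2.

Step 13
Reactants: 19 (2R,3R)-5,7-bis(benzyloxy)-8-Fl-2-[3,4,5-tris(benzyloxy)phenyl]chroman-3-ol
Product: 20 (2R,3R)-8-[(2S,4R)-2-(3,4-dihydroxyphenyl)-7-hydroxychroman-4-yl]-2-(3,4,5-trihydroxyphenyl)chromane-3,5,7-triol
Conditions: H2 (1 atm), Pd(OH)2/C, THF–MeOH–H2O, rt; filtration and freeze-drying under argon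
Reagents that add atoms: none
Why: Hydrogenolysis of all eight benzyl ethers in one neutral step, the usual end of benzylated proanthocyanidin syntheses; the ring benzylic C–O and C–C bonds of flavans normally survive these conditions.

## Compound list

1 | 7-hydroxy-4H-chromen-4-one | O=c1ccoc2cc(O)ccc12 | starting material
2 | 7-(benzyloxy)-4H-chromen-4-one | O=c1ccoc2cc(OCc3ccccc3)ccc12 | intermediate
3 | [3,4-bis(benzyloxy)phenyl]boronic acid | OB(O)c1ccc(OCc2ccccc2)c(OCc2ccccc2)c1 | starting material
4 | (2S)-7-(benzyloxy)-2-[3,4-bis(benzyloxy)phenyl]chroman-4-one | c1ccccc1COc1ccc2c(c1)O[C@H](c1ccc(OCc3ccccc3)c(OCc3ccccc3)c1)CC2=O | intermediate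
5 | (2S,4S)-7-(benzyloxy)-2-[3,4-bis(benzyloxy)phenyl]chroman-4-ol (2,4-cis) | c1ccccc1COc1ccc2c(c1)O[C@H](c1ccc(OCc3ccccc3)c(OCc3ccccc3)c1)C[C@@H]2O | intermediate
6 | 3,5-bis(benzyloxy)phenol | Oc1cc(OCc2ccccc2)cc(OCc2ccccc2)c1 | starting material
7 | 3,5-bis(benzyloxy)-2-{(2S,4R)-7-(benzyloxy)-2-[3,4-bis(benzyloxy)phenyl]chroman-4-yl}phenol (2,4-trans) | c1ccccc1COc1ccc2c(c1)O[C@H](c1ccc(OCc3ccccc3)c(OCc3ccccc3)c1)C[C@H]2c1c(OCc3ccccc3)cc(OCc3ccccc3)cc1O | intermediate
8 | (2S,4R)-4-[2-(allyloxy)-4,6-bis(benzyloxy)phenyl]-7-(benzyloxy)-2-[3,4-bis(benzyloxy)phenyl]chromane | c1ccccc1COc1ccc2c(c1)O[C@H](c1ccc(OCc3ccccc3)c(OCc3ccccc3)c1)C[C@H]2c1c(OCc3ccccc3)cc(OCc3ccccc3)cc1OCC=C | intermediate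
9 | 2-allyl-3,5-bis(benzyloxy)-6-{(2S,4R)-7-(benzyloxy)-2-[3,4-bis(benzyloxy)phenyl]chroman-4-yl}phenol | c1ccccc1COc1ccc2c(c1)O[C@H](c1ccc(OCc3ccccc3)c(OCc3ccccc3)c1)C[C@H]2c1c(OCc3ccccc3)cc(OCc3ccccc3)c(CC=C)c1O | intermediate
10 | 3,4,5-tris(benzyloxy)benzoic acid | OC(=O)c1cc(OCc2ccccc2)c(OCc2ccccc2)c(OCc2ccccc2)c1 | starting material
11 | 3,4,5-tris(benzyloxy)benzoyl chloride | ClC(=O)c1cc(OCc2ccccc2)c(OCc2ccccc2)c(OCc2ccccc2)c1 | intermediate
12 | 2-allyl-3,5-bis(benzyloxy)-6-{(2S,4R)-7-(benzyloxy)-2-[3,4-bis(benzyloxy)phenyl]chroman-4-yl}phenyl 3,4,5-tris(benzyloxy)benzoate | c1ccccc1COc1ccc2c(c1)O[C@H](c1ccc(OCc3ccccc3)c(OCc3ccccc3)c1)C[C@H]2c1c(OCc3ccccc3)cc(OCc3ccccc3)c(CC=C)c1OC(=O)c1cc(OCc3ccccc3)c(OCc3ccccc3)c(OCc3ccccc3)c1 | intermediate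
13 | 3,5-bis(benzyloxy)-2-(2,3-dihydroxypropyl)-6-{(2S,4R)-7-(benzyloxy)-2-[3,4-bis(benzyloxy)phenyl]chroman-4-yl}phenyl 3,4,5-tris(benzyloxy)benzoate (both epimers at the secondary carbinol) | c1ccccc1COc1ccc2c(c1)O[C@H](c1ccc(OCc3ccccc3)c(OCc3ccccc3)c1)C[C@H]2c1c(OCc3ccccc3)cc(OCc3ccccc3)c(CC(O)CO)c1OC(=O)c1cc(OCc3ccccc3)c(OCc3ccccc3)c(OCc3ccccc3)c1 | intermediate
14 | 3,5-bis(benzyloxy)-2-{(2S,4R)-7-(benzyloxy)-2-[3,4-bis(benzyloxy)phenyl]chroman-4-yl}-6-(2-oxoethyl)phenyl 3,4,5-tris(benzyloxy)benzoate | c1ccccc1COc1ccc2c(c1)O[C@H](c1ccc(OCc3ccccc3)c(OCc3ccccc3)c1)C[C@H]2c1c(OCc3ccccc3)cc(OCc3ccccc3)c(CC=O)c1OC(=O)c1cc(OCc3ccccc3)c(OCc3ccccc3)c(OCc3ccccc3)c1 | intermediate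
15 | 5,7-bis(benzyloxy)-8-{(2S,4R)-7-(benzyloxy)-2-[3,4-bis(benzyloxy)phenyl]chroman-4-yl}-2-[3,4,5-tris(benzyloxy)phenyl]-4H-chromene | c1ccccc1COc1ccc2c(c1)O[C@H](c1ccc(OCc3ccccc3)c(OCc3ccccc3)c1)C[C@H]2c1c(OCc3ccccc3)cc(OCc3ccccc3)c2c1OC(c1cc(OCc3ccccc3)c(OCc3ccccc3)c(OCc3ccccc3)c1)=CC2 | intermediate
16 | isopinocampheyl borane adduct of 15: boron on lower C3 trans to the 2-aryl group, H on C2, same spatial arrangement as 17 (CIP 2S,3S because boron ranks below carbon); isopinocampheyl from (+)-α-pinene | c1ccccc1COc1ccc2c(c1)O[C@H](c1ccc(OCc3ccccc3)c(OCc3ccccc3)c1)C[C@H]2c1c(OCc3ccccc3)cc(OCc3ccccc3)c2c1O[C@H](c1cc(OCc3ccccc3)c(OCc3ccccc3)c(OCc3ccccc3)c1)[C@@H]([BH][C@@H]4C[C@@H]5C[C@H]([C@H]4C)C5(C)C)C2 | intermediate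
17 | (2R,3S)-5,7-bis(benzyloxy)-8-{(2S,4R)-7-(benzyloxy)-2-[3,4-bis(benzyloxy)phenyl]chroman-4-yl}-2-[3,4,5-tris(benzyloxy)phenyl]chroman-3-ol (2,3-trans) | c1ccccc1COc1ccc2c(c1)O[C@H](c1ccc(OCc3ccccc3)c(OCc3ccccc3)c1)C[C@H]2c1c(OCc3ccccc3)cc(OCc3ccccc3)c2c1O[C@H](c1cc(OCc3ccccc3)c(OCc3ccccc3)c(OCc3ccccc3)c1)[C@@H](O)C2 | intermediate
18 | (2R)-5,7-bis(benzyloxy)-8-{(2S,4R)-7-(benzyloxy)-2-[3,4-bis(benzyloxy)phenyl]chroman-4-yl}-2-[3,4,5-tris(benzyloxy)phenyl]chroman-3-one | c1ccccc1COc1ccc2c(c1)O[C@H](c1ccc(OCc3ccccc3)c(OCc3ccccc3)c1)C[C@H]2c1c(OCc3ccccc3)cc(OCc3ccccc3)c2c1O[C@H](c1cc(OCc3ccccc3)c(OCc3ccccc3)c(OCc3ccccc3)c1)C(=O)C2 | intermediate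
19 | (2R,3R)-5,7-bis(benzyloxy)-8-{(2S,4R)-7-(benzyloxy)-2-[3,4-bis(benzyloxy)phenyl]chroman-4-yl}-2-[3,4,5-tris(benzyloxy)phenyl]chroman-3-ol (2,3-cis) | c1ccccc1COc1ccc2c(c1)O[C@H](c1ccc(OCc3ccccc3)c(OCc3ccccc3)c1)C[C@H]2c1c(OCc3ccccc3)cc(OCc3ccccc3)c2c1O[C@H](c1cc(OCc3ccccc3)c(OCc3ccccc3)c(OCc3ccccc3)c1)[C@H](O)C2 | intermediate
20 | (2R,3R)-8-[(2S,4R)-2-(3,4-dihydroxyphenyl)-7-hydroxychroman-4-yl]-2-(3,4,5-trihydroxyphenyl)chromane-3,5,7-triol | Oc1ccc2c(c1)O[C@H](c1ccc(O)c(O)c1)C[C@H]2c1c(O)cc(O)c2c1O[C@H](c1cc(O)c(O)c(O)c1)[C@H](O)C2 | target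

## Step count and risks

Total step count: 13. Longest linear sequence: 13 steps (1 → 20); compounds 3, 6 and 10 enter as purchased materials.

Least certain steps:

**Step 9 (key step).** The aldehyde may couple with a second molecule in pinacol fashion or simply be reduced before it meets the hindered ester. The aryl ester C–O bond may be cleaved reductively, and the enol ether may hydrate or shift its double bond on contact with Lewis-acidic titanium or zinc salts. Fallback, from 12 to 15: the ester carbonyl of 12 is methylenated with Cp2TiMe2 (toluene, 70 °C) to the 1-arylvinyl ether F1. Ring-closing metathesis with the second-generation Grubbs catalyst RuCl2(=CHPh)(H2IMes)(PCy3) then joins the vinyl ether carbon to the inner allyl carbon with loss of ethylene. This forms the same C2=C3 bond and ring F, rejoins the route at 15, and bypasses 13 and 14.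

**Step 4.** The cation may be captured para to the hydroxyl of 6, which after the Claisen step would lead to the 4→6 linked isomer, or from the other face to give the 2,4-cis isomer. Oligomerisation through ring A and elimination to the flav-3-ene can also compete. Fallback, from 5 and 6 to 7: Mitsunobu etherification (PPh3, DIAD, THF, 0 °C) gives the aryl flavan-4-yl ether F2. BF3·OEt2 (catalytic, toluene, −78 °C) then promotes a 1,3 shift from oxygen to carbon within a contact ion pair, a known rearrangement of benzyl aryl ethers that reaches only the two equivalent ortho carbons. The same axial preference applies, and the route is rejoined at 7.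

**Step 10.** Reagent control of the face may be poor because the chiral borane meets a crowded, already chiral enol ether, which would give a mixture of lower-unit diastereomers. The addition may be slow, and the β-alkoxy organoborane may eliminate and open ring F. Fallback, from 15 to 19: BH3·SMe2 followed by NaOH and H2O2 gives 17 together with its (2S,3R) diastereomer F3. Dess–Martin oxidation of the mixture gives 18 and its C2 epimer F4. Asymmetric transfer hydrogenation with RuCl(p-cymene)[TsDPEN] of the hand selected to give the 2R,3R alcohol (HCO2H–Et3N) then acts as a dynamic kinetic resolution: the C2 epimers interconvert through the enol while the catalyst reduces the 2R ketone to the cis alcohol, as known for α-aryl cyclic ketones. The route is rejoined at 19.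

**Step 2.** The electron-rich boronic acid 3 may protodeboronate faster than it adds to the electron-rich chromone, and the enantioselectivity may be incomplete. Fallback, from 2 and 3 to 5: addition with an achiral catalyst (Pd(OCOCF3)2, 2,2′-bipyridine) gives the racemic flavanone F5. Kinetic resolution by asymmetric transfer hydrogenation (RuCl(p-cymene)[TsDPEN] of the hand that reduces the 2S ketone faster, HCO2H–Et3N) converts only the 2S enantiomer into the cis alcohol and leaves the 2R ketone behind. The route is rejoined at 5 at the cost of half the material.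

## Further compounds

F1 | step 9 | (2S,4R)-4-{3-allyl-4,6-bis(benzyloxy)-2-[1-(3,4,5-tris(benzyloxy)phenyl)vinyloxy]phenyl}-7-(benzyloxy)-2-[3,4-bis(benzyloxy)phenyl]chromane | c1ccccc1COc1ccc2c(c1)O[C@H](c1ccc(OCc3ccccc3)c(OCc3ccccc3)c1)C[C@H]2c1c(OCc3ccccc3)cc(OCc3ccccc3)c(CC=C)c1OC(=C)c1cc(OCc3ccccc3)c(OCc3ccccc3)c(OCc3ccccc3)c1
F2 | step 4 | (2S,4R)-7-(benzyloxy)-4-[3,5-bis(benzyloxy)phenoxy]-2-[3,4-bis(benzyloxy)phenyl]chromane (2,4-trans) | c1ccccc1COc1ccc2c(c1)O[C@H](c1ccc(OCc3ccccc3)c(OCc3ccccc3)c1)C[C@H]2Oc1cc(OCc3ccccc3)cc(OCc3ccccc3)c1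
F3 | step 10 | (2S,3R)-5,7-bis(benzyloxy)-8-{(2S,4R)-7-(benzyloxy)-2-[3,4-bis(benzyloxy)phenyl]chroman-4-yl}-2-[3,4,5-tris(benzyloxy)phenyl]chroman-3-ol (2,3-trans diastereomer of 17) | c1ccccc1COc1ccc2c(c1)O[C@H](c1ccc(OCc3ccccc3)c(OCc3ccccc3)c1)C[C@H]2c1c(OCc3ccccc3)cc(OCc3ccccc3)c2c1O[C@@H](c1cc(OCc3ccccc3)c(OCc3ccccc3)c(OCc3ccccc3)c1)[C@H](O)C2
F4 | step 10 | (2S)-5,7-bis(benzyloxy)-8-{(2S,4R)-7-(benzyloxy)-2-[3,4-bis(benzyloxy)phenyl]chroman-4-yl}-2-[3,4,5-tris(benzyloxy)phenyl]chroman-3-one (C2 epimer of 18) | c1ccccc1COc1ccc2c(c1)O[C@H](c1ccc(OCc3ccccc3)c(OCc3ccccc3)c1)C[C@H]2c1c(OCc3ccccc3)cc(OCc3ccccc3)c2c1O[C@@H](c1cc(OCc3ccccc3)c(OCc3ccccc3)c(OCc3ccccc3)c1)C(=O)C2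
F5 | step 2 | racemic 7-(benzyloxy)-2-[3,4-bis(benzyloxy)phenyl]chroman-4-one | c1ccccc1COc1ccc2c(c1)OC(c1ccc(OCc3ccccc3)c(OCc3ccccc3)c1)CC2=O
A1 | alternative 1 | 3-(benzyloxy)-6-{(2S,4R)-7-(benzyloxy)-2-[3,4-bis(benzyloxy)phenyl]chroman-4-yl}-2-{3-[3,4,5-tris(benzyloxy)phenyl]prop-2-yn-1-yl}-5-(triisopropylsilyloxy)phenol | c1ccccc1COc1ccc2c(c1)O[C@H](c1ccc(OCc3ccccc3)c(OCc3ccccc3)c1)C[C@H]2c1c(O[Si](C(C)C)(C(C)C)C(C)C)cc(OCc3ccccc3)c(CC#Cc4cc(OCc3ccccc3)c(OCc3ccccc3)c(OCc3ccccc3)c4)c1O
A2 | alternative 1 | (2S,4S)-7-(benzyloxy)-2-[3,4-bis(benzyloxy)phenyl]-4-[(triisopropylsilyloxy)ethynyl]chromane (2,4-trans) | c1ccccc1COc1ccc2c(c1)O[C@H](c1ccc(OCc3ccccc3)c(OCc3ccccc3)c1)C[C@H]2C#CO[Si](C(C)C)(C(C)C)C(C)C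
A3 | alternative 1 | 3-(benzyloxy)-4-{3-[3,4,5-tris(benzyloxy)phenyl]prop-2-yn-1-yl}cyclobut-2-en-1-one (racemic) | O=C1C=C(OCc2ccccc2)C1CC#Cc1cc(OCc2ccccc2)c(OCc2ccccc2)c(OCc2ccccc2)c1
A4 | alternative 2 | nona-O-benzyl ether of 20: (2R,3R)-3,5,7-tris(benzyloxy)-8-{(2S,4R)-7-(benzyloxy)-2-[3,4-bis(benzyloxy)phenyl]chroman-4-yl}-2-[3,4,5-tris(benzyloxy)phenyl]chromane | c1ccccc1COc1ccc2c(c1)O[C@H](c1ccc(OCc3ccccc3)c(OCc3ccccc3)c1)C[C@H]2c1c(OCc3ccccc3)cc(OCc3ccccc3)c2c1O[C@H](c1cc(OCc3ccccc3)c(OCc3ccccc3)c(OCc3ccccc3)c1)[C@H](OCc3ccccc3)C2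
A5 | alternative 2 | (E)-3-{(2R,3R)-3,5,7-tris(benzyloxy)-2-[3,4,5-tris(benzyloxy)phenyl]chroman-8-yl}prop-2-enal | O=C/C=C/c1c(OCc3ccccc3)cc(OCc3ccccc3)c2c1O[C@H](c1cc(OCc3ccccc3)c(OCc3ccccc3)c(OCc3ccccc3)c1)[C@H](OCc3ccccc3)C2
A6 | alternative 2 | 3-(benzyloxy)phenol | Oc1cccc(OCc2ccccc2)c1
A7 | alternative 2 | 1,2-bis(benzyloxy)benzene | c1ccccc1COc1ccccc1OCc1ccccc1
A8 | alternative 3 | octa-O-benzyl ether of 20 with free 3-hydroxyl (identical with 19) | c1ccccc1COc1ccc2c(c1)O[C@H](c1ccc(OCc3ccccc3)c(OCc3ccccc3)c1)C[C@H]2c1c(OCc3ccccc3)cc(OCc3ccccc3)c2c1O[C@H](c1cc(OCc3ccccc3)c(OCc3ccccc3)c(OCc3ccccc3)c1)[C@H](O)C2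
A9 | alternative 3 | 3,5-bis(benzyloxy)-2-{(2S,4R)-7-(benzyloxy)-2-[3,4-bis(benzyloxy)phenyl]chroman-4-yl}-6-({(2R,3S)-3-[3,4,5-tris(benzyloxy)phenyl]oxiran-2-yl}methyl)phenol (cis-epoxide) | c1ccccc1COc1ccc2c(c1)O[C@H](c1ccc(OCc3ccccc3)c(OCc3ccccc3)c1)C[C@H]2c1c(OCc3ccccc3)cc(OCc3ccccc3)c(C[C@H]4O[C@H]4c4cc(OCc3ccccc3)c(OCc3ccccc3)c(OCc3ccccc3)c4)c1O
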